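The route closes the pyran ring (ring F) of the lower catechin unit last, by forming its C4–C4a bond on an already assembled 4β-arylated epicatechin. An epicatechin-derived C4 cation is first joined to 3,5-bis(benzyloxy)phenol; the free phenol is O-alkylated with an enantiopure aryl glycidol and the diol is converted to a terminal epoxide. The key step, an AuCl3/AgOTf-catalysed 6-endo epoxide–arene cyclization, exploits the phloroglucinol ring D: with C8 occupied by the upper unit, C4a is the only free carbon ortho to O1, so the 4→8 pattern is fixed, and epoxide opening releases C3–OH of ring F as the sole free hydroxyl for the 4-hydroxybenzoate.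

Key step: step 9

Remark: flavan numbering (O1, C2, C3, C4, C4a, C5 to C8, C8a) is used for both units; the upper (4-linked) epicatechin unit has rings A, C and B, the lower (8-linked) catechin unit rings D, F and E; compounds 1, 5, 7 and all reagents are taken as commercial.

Step 1
Reactants: 1 (−)-epicatechin
Product: 3 penta-O-benzyl-epicatechin, via tetra-O-benzyl-epicatechin 2 (not isolated)
Conditions: BnBr (6 equiv), K2CO3, DMF, 0 °C → rt; then NaH, 0 °C → rt
Reagents that add atoms: benzyl bromide BrCc1ccccc1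
Why: Williamson etherification in which K2CO3 first caps the four phenols (avoiding C-benzylation and base-induced C2 epimerisation of free phenoxides) and NaH then benzylates the remaining C3–OH in the same pot, no stereocentre being touched.

Step 2
Reactants: 3 penta-O-benzyl-epicatechin
Product: 4 penta-O-benzyl-4β-(2-ethoxyethoxy)-epicatechin
Conditions: DDQ (2 equiv), 2-ethoxyethanol (5 equiv), CH2Cl2, rt
Reagents that add atoms: 2-ethoxyethanol CCOCCO
Why: DDQ abstracts hydride from the doubly benzylic C4 next to the electron-rich ring A and the alcohol captures the cation anti to the C3 benzyloxy group (benzylic oxidative etherification), giving the 4β-ether whose configuration is immaterial because C4 is re-ionised in step 3.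

Step 3
Reactants: 4 penta-O-benzyl-4β-(2-ethoxyethoxy)-epicatechin; 5 3,5-bis(benzyloxy)phenol (3 equiv)
Product: 6 4β-[2-hydroxy-4,6-bis(benzyloxy)phenyl]-penta-O-benzyl-epicatechin
Conditions: TMSOTf (0.2 equiv), CH2Cl2, −78 → −40 °C
Reagents that add atoms: none
Why: TMSOTf ionises the C4 ether and the cation undergoes Friedel–Crafts alkylation by 5 at a carbon ortho to its free OH (the para carbon is flanked by two benzyloxy groups, and excess 5 suppresses twofold alkylation), attack anti to the α-oriented C3-OBn and C2-aryl groups setting the 4β configuration of the target.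

Step 4
Reactants: 7 3,4-bis(benzyloxy)benzaldehyde
Product: 8 ethyl (E)-3-[3,4-bis(benzyloxy)phenyl]prop-2-enoate
Conditions: (EtO)2P(O)CH2CO2Et, NaH, THF, 0 °C → rt
Reagents that add atoms: triethyl phosphonoacetate CCOC(=O)CP(=O)(OCC)OCC
Why: Horner–Wadsworth–Emmons olefination with a stabilised phosphonate anion, which should give the E-alkene.

Step 5
Reactants: 8 ethyl (E)-3-[3,4-bis(benzyloxy)phenyl]prop-2-enoate
Product: 9 (E)-3-[3,4-bis(benzyloxy)phenyl]prop-2-en-1-ol
Conditions: iBu2AlH (2.5 equiv), CH2Cl2, −78 °C; aq. potassium sodium tartrate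
Reagents that add atoms: none
Why: 1,2-reduction of the conjugated ester by the aluminium hydride to the allylic alcohol without touching the alkene.

Step 6
Reactants: 9 (E)-3-[3,4-bis(benzyloxy)phenyl]prop-2-en-1-ol
Product: 10 [(2S,3S)-3-[3,4-bis(benzyloxy)phenyl]oxiran-2-yl]methanol
Conditions: Ti(OiPr)4 (10 mol%), L-(+)-diisopropyl tartrate (12 mol%), t-BuOOH, 4 Å MS, CH2Cl2, −20 °C; cold basic work-up
Reagents that add atoms: tert-butyl hydroperoxide CC(C)(C)OO
Why: Sharpless asymmetric epoxidation, in which the L-(+)-tartrate titanium complex delivers oxygen to the face of the E-allylic alcohol that gives the (2S,3S)-epoxide, thereby setting the future C3 of the lower unit.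

Step 7
Reactants: 6 4β-[2-hydroxy-4,6-bis(benzyloxy)phenyl]-penta-O-benzyl-epicatechin; 10 [(2S,3S)-3-[3,4-bis(benzyloxy)phenyl]oxiran-2-yl]methanol (1.5 equiv)
Product: 11 (2S,3R)-3-aryl-3-aryloxy-propane-1,2-diol (erythro)
Conditions: NaOH (1 equiv), H2O/1,4-dioxane, 70 °C
Reagents that add atoms: none
Why: The phenoxide opens the 2,3-epoxy alcohol by SN2 attack at the benzylic carbon (activated by the aryl group, the other epoxide carbon being deactivated by the neighbouring C1–O), so inversion there sets the future C2 (R) while the untouched C–O bond carries the future C3 (S), giving the erythro diol needed for a 2,3-trans ring.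

Step 8
Reactants: 11 (2S,3R)-3-aryl-3-aryloxy-propane-1,2-diol
Product: 13 terminal epoxy aryl ether, via primary tosylate 12 (not isolated)
Conditions: NaH (2.2 equiv), 1-(p-toluenesulfonyl)imidazole (1.05 equiv), THF, 0 °C → rt
Reagents that add atoms: 1-(p-toluenesulfonyl)imidazole Cc1ccc(cc1)S(=O)(=O)n1ccnc1 (its tosyl group is carried only by 12 and leaves again on ring closure)
Why: The primary alkoxide is sulfonylated selectively and the neighbouring secondary alkoxide displaces the tosylate (intramolecular Williamson etherification, 3-exo-tet), so the carbinol C–O bond is kept and its configuration retained.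

Step 9
Reactants: 13 terminal epoxy aryl ether
Product: 14 protected dimer (lower C3–OH free)
Conditions: AuCl3 (5 mol%), AgOTf (15 mol%), ClCH2CH2Cl, 0 °C → rt
Reagents that add atoms: none
Why: The cationic trivalent gold species formed from AuCl3 and AgOTf activates the terminal epoxide, the electron-rich ring D attacks the epoxide CH2 through its only free carbon ortho to the ether oxygen, and the Wheland intermediate rearomatises while the gold alkoxide is protonated. The closest known reaction type is the AuCl3/AgOTf-catalysed intramolecular Friedel–Crafts cycloalkylation of aryl glycidyl ethers to 3-chromanols, which has been applied to 2-aryl-3-chromanols of the catechin type. Ring F is closed in the 6-endo-tet mode, with attack at the terminal epoxide carbon and both epoxide carbons ending in the ring. No new stereocentre is created: the C–O bond at the epoxide CH is not broken, so C3 keeps the S configuration from step 6 and C2 the R configuration from step 7, which gives the 2,3-trans (catechin) ring. The step needs 6-endo over 5-exo selectivity, which SN2-like attack at the unhindered primary carbon should secure because the internal carbon is deactivated by the adjacent C–OAr bond; it also needs site selectivity on the arene, secured because the other ortho position of ring D carries the upper unit and the remaining C–H (future C6) is para to the ether oxygen and cannot reach the epoxide. Low catalyst loading and temperature are chosen to keep the acid-sensitive benzylic C2–O ether and the C4–C8 interflavan bond intact.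

Step 10
Reactants: 14 protected dimer
Product: 15 the lower 3-O-[4-(benzyloxy)benzoate] of 14
Conditions: 4-(benzyloxy)benzoyl chloride (1.5 equiv), Et3N, DMAP (cat.), CH2Cl2, 0 °C → rt
Reagents that add atoms: 4-(benzyloxy)benzoyl chloride O=C(Cl)c1ccc(OCc2ccccc2)cc1
Why: DMAP-catalysed acylation of the only free hydroxyl of 14, the lower C3–OH released in step 9, the upper C3 oxygen being a benzyl ether, so the ester is placed without any differentiation of the two secondary alcohols.

Step 11
Reactants: 15 the lower 3-O-[4-(benzyloxy)benzoate] of 14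
Product: 16 CNP0288594.1
Conditions: H2 (1 atm), Pd(OH)2/C, THF/MeOH/H2O, rt
Reagents that add atoms: none
Why: Heterogeneous hydrogenolysis should cleave all ten O-benzyl groups (nine aryl benzyl ethers and the upper C3 benzyl ether), while the aryl ester, the cyclic benzylic C2–O1 ethers and the C4–C8 bond survive these mild neutral conditions.

Compound list

1 | (−)-epicatechin, (2R,3R)-2-(3,4-dihydroxyphenyl)chromane-3,5,7-triol | O[C@@H]1Cc2c(O)cc(O)cc2O[C@@H]1c1ccc(O)c(O)c1 | starting material
2 | 5,7,3',4'-tetra-O-benzyl-(−)-epicatechin (C3–OH free) | O[C@@H]1Cc2c(OCc3ccccc3)cc(OCc3ccccc3)cc2O[C@@H]1c1ccc(OCc2ccccc2)c(OCc2ccccc2)c1 | intermediate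
3 | 3,5,7,3',4'-penta-O-benzyl-(−)-epicatechin | c1ccccc1CO[C@@H]1Cc2c(OCc3ccccc3)cc(OCc3ccccc3)cc2O[C@@H]1c1ccc(OCc2ccccc2)c(OCc2ccccc2)c1 | intermediate
4 | 3,5,7,3',4'-penta-O-benzyl-4β-(2-ethoxyethoxy)-epicatechin (C4–O trans to C3–O) | CCOCCO[C@H]1c2c(OCc3ccccc3)cc(OCc3ccccc3)cc2O[C@H](c2ccc(OCc3ccccc3)c(OCc3ccccc3)c2)[C@@H]1OCc1ccccc1 | intermediate
5 | 3,5-bis(benzyloxy)phenol | Oc1cc(OCc2ccccc2)cc(OCc2ccccc2)c1 | starting material
6 | 4β-[2-hydroxy-4,6-bis(benzyloxy)phenyl]-3,5,7,3',4'-penta-O-benzyl-epicatechin (aryl trans to C3–O) | Oc1cc(OCc2ccccc2)cc(OCc2ccccc2)c1[C@H]1c2c(OCc3ccccc3)cc(OCc3ccccc3)cc2O[C@H](c2ccc(OCc3ccccc3)c(OCc3ccccc3)c2)[C@@H]1OCc1ccccc1 | intermediate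
7 | 3,4-bis(benzyloxy)benzaldehyde | O=Cc1ccc(OCc2ccccc2)c(OCc2ccccc2)c1 | starting material
8 | ethyl (E)-3-[3,4-bis(benzyloxy)phenyl]prop-2-enoate | CCOC(=O)/C=C/c1ccc(OCc2ccccc2)c(OCc2ccccc2)c1 | intermediate
9 | (E)-3-[3,4-bis(benzyloxy)phenyl]prop-2-en-1-ol | OC/C=C/c1ccc(OCc2ccccc2)c(OCc2ccccc2)c1 | intermediate
10 | [(2S,3S)-3-[3,4-bis(benzyloxy)phenyl]oxiran-2-yl]methanol | OC[C@@H]1O[C@H]1c1ccc(OCc2ccccc2)c(OCc2ccccc2)c1 | intermediate
11 | (2S,3R)-3-[3,4-bis(benzyloxy)phenyl]-3-(aryloxy)propane-1,2-diol, aryl = 3,5-bis(benzyloxy)-2-(penta-O-benzyl-epicatechin-4β-yl)phenyl | OC[C@H](O)[C@H](Oc1cc(OCc2ccccc2)cc(OCc2ccccc2)c1[C@H]1c2c(OCc3ccccc3)cc(OCc3ccccc3)cc2O[C@H](c2ccc(OCc3ccccc3)c(OCc3ccccc3)c2)[C@@H]1OCc1ccccc1)c1ccc(OCc2ccccc2)c(OCc2ccccc2)c1 | intermediate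
12 | primary mono-p-toluenesulfonate of 11 | Cc1ccc(cc1)S(=O)(=O)OC[C@H](O)[C@H](Oc1cc(OCc2ccccc2)cc(OCc2ccccc2)c1[C@H]1c2c(OCc3ccccc3)cc(OCc3ccccc3)cc2O[C@H](c2ccc(OCc3ccccc3)c(OCc3ccccc3)c2)[C@@H]1OCc1ccccc1)c1ccc(OCc2ccccc2)c(OCc2ccccc2)c1 | intermediate
13 | (S)-2-[(R)-[3,4-bis(benzyloxy)phenyl](aryloxy)methyl]oxirane, aryl as in 11 | C1O[C@@H]1[C@H](Oc1cc(OCc2ccccc2)cc(OCc2ccccc2)c1[C@H]1c2c(OCc3ccccc3)cc(OCc3ccccc3)cc2O[C@H](c2ccc(OCc3ccccc3)c(OCc3ccccc3)c2)[C@@H]1OCc1ccccc1)c1ccc(OCc2ccccc2)c(OCc2ccccc2)c1 | intermediate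
14 | protected (4β→8) dimer, 3,5,7,3',4'-penta-O-benzyl upper unit, 5,7,3',4'-tetra-O-benzyl lower unit (2R,3S) with free C3–OH | O[C@H]1Cc2c(OCc3ccccc3)cc(OCc3ccccc3)c([C@H]3c4c(OCc5ccccc5)cc(OCc5ccccc5)cc4O[C@H](c4ccc(OCc5ccccc5)c(OCc5ccccc5)c4)[C@@H]3OCc3ccccc3)c2O[C@@H]1c1ccc(OCc2ccccc2)c(OCc2ccccc2)c1 | intermediate
15 | 3-O-[4-(benzyloxy)benzoate] of 14 at the lower C3 oxygen | O=C(O[C@H]1Cc2c(OCc3ccccc3)cc(OCc3ccccc3)c([C@H]3c4c(OCc5ccccc5)cc(OCc5ccccc5)cc4O[C@H](c4ccc(OCc5ccccc5)c(OCc5ccccc5)c4)[C@@H]3OCc3ccccc3)c2O[C@@H]1c1ccc(OCc2ccccc2)c(OCc2ccccc2)c1)c1ccc(OCc2ccccc2)cc1 | intermediate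
16 | target, upper unit (2R,3R,4R), lower unit (2R,3S), ester on the lower C3 oxygen | O=C(O[C@H]1Cc2c(O)cc(O)c([C@H]3c4c(O)cc(O)cc4O[C@H](c4ccc(O)c(O)c4)[C@@H]3O)c2O[C@@H]1c1ccc(O)c(O)c1)c1ccc(O)cc1 | target

Total step count: 11. Longest linear sequence: 8 steps (steps 1, 2, 3, 7, 8, 9, 10, 11 from 1; the branch 4, 5, 6 joins at step 7 and is equally long).

Steps most likely to fail

Step 9. The arene may attack the internal epoxide carbon (5-exo closure to a dihydrobenzofuran), the activated epoxide may undergo hydride shift to an aldehyde (Meinwald rearrangement), or the Lewis acid may ionise the benzylic C2–O aryl ether or the upper C4–aryl bond, including ipso attack with loss of the flavanyl cation. The fallback closes ring F before the upper unit is attached, on a substrate with two equivalent ortho carbons and no acid-labile 4-arylflavan unit; it also bypasses the site-selectivity question of step 3. It sets out from 5 and 10 and returns to the route at 14. Phenol 5 is opened onto 10 with NaOH in aqueous dioxane to give (2S,3R)-3-[3,4-bis(benzyloxy)phenyl]-3-[3,5-bis(benzyloxy)phenoxy]propane-1,2-diol F1. NaH and 1-(p-toluenesulfonyl)imidazole then give, through the primary mono-tosylate of this diol F2, the terminal epoxide (S)-2-[(R)-[3,4-bis(benzyloxy)phenyl][3,5-bis(benzyloxy)phenoxy]methyl]oxirane F3. AuCl3/AgOTf cyclisation of F3 should give 5,7,3',4'-tetra-O-benzyl-(+)-catechin F4. F4 (3 equiv) is finally alkylated at C8 by the cation generated from 4 (TMSOTf, CH2Cl2, −78 °C), the established C8- and 4β-selective Friedel–Crafts coupling of benzylated flavan-3-ols, which delivers 14.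

Step 7. Under the aqueous base the epoxy alcohol may undergo Payne rearrangement and be opened at the primary carbon, hydroxide may compete with the ortho-hindered phenoxide, or the electron-rich benzylic epoxide may open with partial loss of stereochemical fidelity. The fallback blocks the Payne pathway and moves to an anhydrous medium; it sets out from 10 and returns at 11. Compound 10 is silylated (t-BuMe2SiCl, imidazole, DMF) to the tert-butyldimethylsilyl ether of 10 F5. The caesium phenoxide of 6 (Cs2CO3, DMF, 80 °C) opens F5 at the benzylic carbon to the 1-O-tert-butyldimethylsilyl ether of 11 F6. Bu4NF in THF then frees the primary hydroxyl to give 11.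

Step 6. The 2,3-epoxy alcohol 10 carries a para-alkoxyphenyl group on the epoxide and may be opened by the titanium Lewis acid, by isopropanol or tartrate, or on work-up, eroding yield and enantiomeric purity. The fallback makes the acid-stable, non-benzylic Payne isomer instead and generates 10 only in base; it sets out from 7 and returns at 10. CH2=CHMgBr adds to 7 to give racemic 1-[3,4-bis(benzyloxy)phenyl]prop-2-en-1-ol F7. Sharpless kinetic resolution (Ti(OiPr)4, L-(+)-diisopropyl tartrate, t-BuOOH 0.6 equiv, CH2Cl2, −20 °C) should epoxidise the fast-reacting enantiomer to the erythro epoxy alcohol (S)-[3,4-bis(benzyloxy)phenyl][(2R)-oxiran-2-yl]methanol F8. In NaOH/aqueous dioxane F8 equilibrates by Payne rearrangement (inversion at the epoxide CH) to the more substituted, aryl-conjugated epoxide 10, which is consumed in that same basic medium in step 7.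

Further compounds

F1 | step 9 | (2S,3R)-3-[3,4-bis(benzyloxy)phenyl]-3-[3,5-bis(benzyloxy)phenoxy]propane-1,2-diol | OC[C@H](O)[C@H](Oc1cc(OCc2ccccc2)cc(OCc2ccccc2)c1)c1ccc(OCc2ccccc2)c(OCc2ccccc2)c1
F2 | step 9 | primary mono-p-toluenesulfonate of F1 | Cc1ccc(cc1)S(=O)(=O)OC[C@H](O)[C@H](Oc1cc(OCc2ccccc2)cc(OCc2ccccc2)c1)c1ccc(OCc2ccccc2)c(OCc2ccccc2)c1
F3 | step 9 | (S)-2-[(R)-[3,4-bis(benzyloxy)phenyl][3,5-bis(benzyloxy)phenoxy]methyl]oxirane | C1O[C@@H]1[C@H](Oc1cc(OCc2ccccc2)cc(OCc2ccccc2)c1)c1ccc(OCc2ccccc2)c(OCc2ccccc2)c1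
F4 | step 9 | 5,7,3',4'-tetra-O-benzyl-(+)-catechin, (2R,3S) | O[C@H]1Cc2c(OCc3ccccc3)cc(OCc3ccccc3)cc2O[C@@H]1c1ccc(OCc2ccccc2)c(OCc2ccccc2)c1
F5 | step 7 | tert-butyldimethylsilyl ether of 10 | CC(C)(C)[Si](C)(C)OC[C@@H]1O[C@H]1c1ccc(OCc2ccccc2)c(OCc2ccccc2)c1
F6 | step 7 | 1-O-tert-butyldimethylsilyl ether of 11 | CC(C)(C)[Si](C)(C)OC[C@H](O)[C@H](Oc1cc(OCc2ccccc2)cc(OCc2ccccc2)c1[C@H]1c2c(OCc3ccccc3)cc(OCc3ccccc3)cc2O[C@H](c2ccc(OCc3ccccc3)c(OCc3ccccc3)c2)[C@@H]1OCc1ccccc1)c1ccc(OCc2ccccc2)c(OCc2ccccc2)c1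
F7 | step 6 | racemic 1-[3,4-bis(benzyloxy)phenyl]prop-2-en-1-ol | OC(C=C)c1ccc(OCc2ccccc2)c(OCc2ccccc2)c1
F8 | step 6 | (S)-[3,4-bis(benzyloxy)phenyl][(2R)-oxiran-2-yl]methanol | O[C@@H](c1ccc(OCc2ccccc2)c(OCc2ccccc2)c1)[C@H]1CO1
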